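**Plan**

- Retrosynthesis: the two 4-methoxybenzyl ethers come off last. Ring C is cut at O1–C2 and C2–C3 (C2 from DMF-DMA), which leaves the 2-hydroxydeoxybenzoin 21.
- Ring A is cut at C4a–C8a, C5–C6 and C8–C8a. This is possible because ring A has four different neighbours in fixed order (OH on C8a, the carbon chain on C4a, OMe on C5, oxygen on C7, H on C6 and C8). A 3-alkoxyvinylketene (C8a, C6, C7, C8) and a 1-methoxyalkyne (C4a, C5) deliver exactly this pattern.
- The alkyne is cut at C4–C4a (acetylide addition) and C3–C4 (Wittig homologation) back to a ring B benzaldehyde; its prenyl group comes from a Stille coupling on a bromide made from 5-bromovanillin.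
- Forward: ring B is dressed and extended to alkyne 11 (steps 1–8), cyclobutenone 14 is made separately (steps 9–10), ring A is built in step 11, ring C is closed in step 14, and step 15 frees the phenols.
- Stereochemistry: the target has no stereocentre. The carbinol carbon of 10, 11, 19 and 20 is carried as a racemate and becomes the C4 carbonyl in step 13.

Key step: step 11

Abbreviations: PMB = 4-methoxybenzyl; TBS = tert-butyldimethylsilyl; ArB = 4-methoxy-3-[(4-methoxybenzyl)oxy]-5-(3-methylbut-2-en-1-yl)phenyl (protected ring B); DMP = Dess–Martin periodinane; DMF-DMA = N,N-dimethylformamide dimethyl acetal.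

Assumption: in step 1 the cleaved O-methyl group is taken to end up on pyridine (as N-methylpyridinium chloride) and not to leave as chloromethane.

**Route**

Step 1
Reactants: 1 5-bromovanillin
Product: 2 3-bromo-4,5-dihydroxybenzaldehyde
Conditions: AlCl3, pyridine, CH2Cl2, reflux; then aq. HCl
Reagents that add atoms: none
Why: Aluminium-assisted cleavage of an aryl methyl ether ortho to a free phenol, in which AlCl3 forms a five-membered catecholate chelate that activates only the neighbouring OMe group toward demethylation by pyridine, a well-used transformation of 5-bromovanillin that leaves the aldehyde and the bromide untouched.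

Step 2
Reactants: 2 3-bromo-4,5-dihydroxybenzaldehyde
Product: 3 3-bromo-5-hydroxy-4-methoxybenzaldehyde
Conditions: MeI (1.05 equiv), Li2CO3, DMF, 40 °C
Reagents that add atoms: iodomethane, CI
Why: Regioselective Williamson O-methylation, in which the 4-OH (para to the formyl group and flanked by bromine) is the more acidic phenol, so the weak base Li2CO3 forms only its phenoxide and one equivalent of MeI methylates it, as is standard for 3,4-dihydroxybenzaldehydes.

Step 3
Reactants: 3 3-bromo-5-hydroxy-4-methoxybenzaldehyde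
Product: 4 3-bromo-4-methoxy-5-(PMB-oxy)benzaldehyde
Conditions: PMBCl, K2CO3, DMF, rt
Reagents that add atoms: 4-methoxybenzyl chloride, COc1ccc(CCl)cc1
Why: Williamson etherification of the remaining phenol installs a PMB ether that should tolerate organotin coupling, ylides, acetylides, fluoride, dilute aqueous acid and heat and that is removed at the end by acidolysis.

Step 4
Reactants: 4 3-bromo-4-methoxy-5-(PMB-oxy)benzaldehyde
Product: 5 4-methoxy-3-(PMB-oxy)-5-(3-methylbut-2-en-1-yl)benzaldehyde (ArB-CHO)
Conditions: Bu3SnCH2CH=CMe2, Pd(PPh3)4 (5 mol %), DMF, 100 °C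
Reagents that add atoms: tributyl(3-methylbut-2-en-1-yl)stannane, CC(C)=CC[Sn](CCCC)(CCCC)CCCC
Why: Stille cross-coupling (oxidative addition of the aryl bromide to zerovalent palladium, transmetalation from the prenylstannane, reductive elimination at the unhindered terminus of the allyl ligand) is an established way to place a linear prenyl group on an arene in the presence of an aldehyde.

Step 5
Reactants: 5 ArB-CHO
Product: 6 ArB-CH=CH-OMe (E/Z mixture)
Conditions: Ph3P(CH2OMe)Cl, KOtBu, THF, 0 °C → rt
Reagents that add atoms: (methoxymethyl)triphenylphosphonium chloride, COC[P+](c1ccccc1)(c1ccccc1)c1ccccc1.[Cl-]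
Why: Wittig olefination with the methoxymethylene ylide converts the non-enolisable aldehyde into the homologous methyl enol ether, whose E/Z mixture is inconsequential because both isomers hydrolyse to the same aldehyde.

Step 6
Reactants: 6 ArB-CH=CH-OMe
Product: 7 2-ArB-acetaldehyde
Conditions: 2 M HCl, THF, rt
Reagents that add atoms: water, O
Why: Acid-catalysed enol ether hydrolysis (C-protonation, then hemiacetal collapse) gives the one-carbon-homologated arylacetaldehyde under dilute acid at room temperature, conditions under which an aryl PMB ether and a trisubstituted alkene are expected to persist.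

Step 7
Reactants: 7 2-ArB-acetaldehyde; 8 chloroacetaldehyde dimethyl acetal
Product: 10 racemic 4-methoxy-1-ArB-but-3-yn-2-ol, via lithium methoxyacetylide 9 (not isolated)
Conditions: 8, LiNEt2 (3 equiv, from n-BuLi and Et2NH), THF, 0 °C; then 7, −78 °C; aq. NaHCO3
Reagents that add atoms: none
Why: Lithium diethylamide converts the chloroacetal by loss of methanol and then HCl into methoxyacetylene and deprotonates it, and the resulting lithium acetylide 9 adds to the aldehyde at −78 °C faster than it enolises it (acetylide 1,2-addition); the new carbinol centre forms without control as a racemate, which is acceptable because this carbon becomes the C4 carbonyl.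

Step 8
Reactants: 10 racemic 4-methoxy-1-ArB-but-3-yn-2-ol
Product: 11 racemic tert-butyl[(4-methoxy-1-ArB-but-3-yn-2-yl)oxy]dimethylsilane
Conditions: TBSCl, imidazole, DMF, rt
Reagents that add atoms: tert-butyldimethylsilyl chloride, CC(C)(C)[Si](C)(C)Cl
Why: Silylation of the secondary propargylic alcohol with TBSCl and imidazole runs under buffered, non-acidic conditions that spare the acid-sensitive 1-alkynyl ether and removes the free hydroxyl that would otherwise intercept the ketene in step 11.

Step 9
Reactants: 12 3-ethoxycyclobut-2-en-1-one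
Product: 13 cyclobutane-1,3-dione
Conditions: 1 M HCl, THF–H2O, 0 °C → rt; concentration in the cold
Reagents that add atoms: water, O
Why: Acid-catalysed hydrolysis of the vinylogous ester (addition of water at C3, loss of ethanol) is the classical preparation of cyclobutane-1,3-dione, which is used directly because it is a strong and moisture-sensitive vinylogous acid.

Step 10
Reactants: 13 cyclobutane-1,3-dione
Product: 14 3-(PMB-oxy)cyclobut-2-en-1-one
Conditions: 4-MeOC6H4CH2OH, PPh3, DIAD, THF, 0 °C → rt
Reagents that add atoms: 4-methoxybenzyl alcohol, COc1ccc(CO)cc1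
Why: Mitsunobu alkylation, in which the strongly acidic enol form of the dione protonates the betaine and its oxygen then displaces triphenylphosphine oxide from the benzylic alkoxyphosphonium ion by SN2, the usual O-alkylation outcome for cyclic 1,3-diones and tetronic acids.

Step 11
Reactants: 11 racemic tert-butyl[(4-methoxy-1-ArB-but-3-yn-2-yl)oxy]dimethylsilane; 14 3-(PMB-oxy)cyclobut-2-en-1-one
Product: 19 racemic 2-[1-(TBS-oxy)-2-ArB-ethyl]-3-methoxy-5-(PMB-oxy)phenol, via vinylketene 15 (not isolated), via vinylcyclobutenone 16 (not isolated), via dienylketene 17 (not isolated), via cyclohexadienone 18 (not isolated)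
Conditions: 14 (1.5 equiv), PhMe, 80 °C then 110 °C, sealed tube, argon
Reagents that add atoms: none
Why: Heating opens cyclobutenone 14 by 4π electrocyclic cleavage of its C1–C4 bond to the 3-alkoxyvinylketene 15, whose electrophilic ketene carbon is attacked by the nucleophilic carbon of ynol ether 11 remote from the methoxy group in a regiospecific [2+2] cycloaddition that forms C4a–C8a and C5–C6 of 16. A second 4π opening of 16 gives dienylketene 17, ring A then closes by thermal disrotatory 6π electrocyclisation (forming C8–C8a) to cyclohexadienone 18, and tautomerisation delivers phenol 19. The closest known reaction type is the Danheiser benzannulation of cyclobutenones with 1-alkoxy- and 1-silyloxyalkynes to resorcinol monoethers, applied here with a vinylogous-ester cyclobutenone so that C7 also carries oxygen. No stereocentre is created in 19, since the carbinol centre of 11 is a racemic spectator and the ring stereocentre of 16 disappears on ring opening. The one selectivity needed is the orientation of the [2+2] step, which the polarisation of the methoxyalkyne secures, so that the methoxy carbon becomes C5 next to the side chain on C4a, the ketene oxygen becomes the C8a hydroxyl and the PMB-oxy carbon becomes C7. The silyl ether, the PMB ethers, the prenyl alkene and the aryl methyl ether are expected to be inert to neutral thermolysis in toluene.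

Step 12
Reactants: 19 racemic 2-[1-(TBS-oxy)-2-ArB-ethyl]-3-methoxy-5-(PMB-oxy)phenol
Product: 20 racemic 2-(1-hydroxy-2-ArB-ethyl)-3-methoxy-5-(PMB-oxy)phenol
Conditions: TBAF, THF, 0 °C → rt
Reagents that add atoms: none
Why: Fluoride-induced cleavage of the secondary TBS ether (driven by the strong Si–F bond) under basic to neutral conditions frees the benzylic alcohol without exposing this acid-labile, doubly ortho-oxygenated carbinol or the PMB ethers to acid.

Step 13
Reactants: 20 racemic 2-(1-hydroxy-2-ArB-ethyl)-3-methoxy-5-(PMB-oxy)phenol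
Product: 21 2-ArB-1-[2-hydroxy-6-methoxy-4-(PMB-oxy)phenyl]ethan-1-one
Conditions: DMP, NaHCO3, CH2Cl2, 0 °C
Reagents that add atoms: none
Why: Dess–Martin oxidation of the secondary benzylic alcohol under bicarbonate buffering at 0 °C should give the aryl ketone, ligand exchange at iodine by the alcohol being faster than attack on the phenol, and the product is stabilised by the hydrogen bond between the C8a hydroxyl and the new carbonyl; the racemic stereocentre is erased here.

Step 14
Reactants: 21 2-ArB-1-[2-hydroxy-6-methoxy-4-(PMB-oxy)phenyl]ethan-1-one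
Product: 23 3-ArB-5-methoxy-7-(PMB-oxy)-4H-chromen-4-one, via enaminone 22 (not isolated)
Conditions: Me2NCH(OMe)2, PhMe, 90 °C
Reagents that add atoms: N,N-dimethylformamide dimethyl acetal, COC(OC)N(C)C
Why: Condensation of the doubly activated methylene with DMF-DMA gives enaminone 22, and the ortho phenol then adds to the enamine carbon in a 6-endo addition–elimination that expels dimethylamine and closes ring C, which is the standard deoxybenzoin route to isoflavones.

Step 15
Reactants: 23 3-ArB-5-methoxy-7-(PMB-oxy)-4H-chromen-4-one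
Product: 24 7-hydroxy-3-[3-hydroxy-4-methoxy-5-(3-methylbut-2-en-1-yl)phenyl]-5-methoxy-4H-chromen-4-one
Conditions: TFA, anisole (excess), CH2Cl2, 0 °C
Reagents that add atoms: none
Why: Acidolysis of the two aryl PMB ethers (SN1 ionisation to the 4-methoxybenzyl cation, which anisole traps by Friedel–Crafts alkylation) liberates the C7 and C3' phenols, while the aryl methyl ethers, the chromone and, at 0 °C with short exposure, the prenyl alkene are expected to survive.

**Compound list**

1 | 5-bromovanillin (3-bromo-4-hydroxy-5-methoxybenzaldehyde) | COc1cc(C=O)cc(Br)c1O | starting material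
2 | 3-bromo-4,5-dihydroxybenzaldehyde | O=Cc1cc(O)c(O)c(Br)c1 | intermediate
3 | 3-bromo-5-hydroxy-4-methoxybenzaldehyde | COc1c(O)cc(C=O)cc1Br | intermediate
4 | 3-bromo-4-methoxy-5-[(4-methoxybenzyl)oxy]benzaldehyde | COc1ccc(COc2cc(C=O)cc(Br)c2OC)cc1 | intermediate
5 | 4-methoxy-3-[(4-methoxybenzyl)oxy]-5-(3-methylbut-2-en-1-yl)benzaldehyde (ArB-CHO) | COc1ccc(COc2cc(C=O)cc(CC=C(C)C)c2OC)cc1 | intermediate
6 | 2-methoxy-1-[(4-methoxybenzyl)oxy]-5-(2-methoxyethenyl)-3-(3-methylbut-2-en-1-yl)benzene, E/Z mixture | COC=Cc1cc(CC=C(C)C)c(OC)c(OCc2ccc(OC)cc2)c1 | intermediate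
7 | 2-{4-methoxy-3-[(4-methoxybenzyl)oxy]-5-(3-methylbut-2-en-1-yl)phenyl}acetaldehyde | O=CCc1cc(CC=C(C)C)c(OC)c(OCc2ccc(OC)cc2)c1 | intermediate
8 | chloroacetaldehyde dimethyl acetal (2-chloro-1,1-dimethoxyethane) | COC(CCl)OC | starting material
9 | lithium methoxyacetylide (formed in the flask) | [Li]C#COC | intermediate
10 | racemic 4-methoxy-1-ArB-but-3-yn-2-ol | COC#CC(O)Cc1cc(CC=C(C)C)c(OC)c(OCc2ccc(OC)cc2)c1 | intermediate
11 | racemic tert-butyl[(4-methoxy-1-ArB-but-3-yn-2-yl)oxy]dimethylsilane | COC#CC(O[Si](C)(C)C(C)(C)C)Cc1cc(CC=C(C)C)c(OC)c(OCc2ccc(OC)cc2)c1 | intermediate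
12 | 3-ethoxycyclobut-2-en-1-one | CCOC1=CC(=O)C1 | starting material
13 | cyclobutane-1,3-dione | O=C1CC(=O)C1 | intermediate
14 | 3-[(4-methoxybenzyl)oxy]cyclobut-2-en-1-one | COc1ccc(COC2=CC(=O)C2)cc1 | intermediate
15 | 3-[(4-methoxybenzyl)oxy]buta-1,3-dien-1-one (vinylketene, formed in the flask) | C=C(OCc1ccc(OC)cc1)C=C=O | intermediate
16 | 2-[1-(TBS-oxy)-2-ArB-ethyl]-3-methoxy-4-{1-[(4-methoxybenzyl)oxy]ethenyl}cyclobut-2-en-1-one (diastereomer mixture, formed in the flask) | COC1=C(C(O[Si](C)(C)C(C)(C)C)Cc2cc(CC=C(C)C)c(OC)c(OCc3ccc(OC)cc3)c2)C(=O)C1C(=C)OCc1ccc(OC)cc1 | intermediate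
17 | 2-[1-(TBS-oxy)-2-ArB-ethyl]-3-methoxy-5-[(4-methoxybenzyl)oxy]hexa-1,3,5-trien-1-one (dienylketene, isomer with ketene and vinyl cis, formed in the flask) | C=C(OCc1ccc(OC)cc1)/C=C(OC)\C(=C=O)C(O[Si](C)(C)C(C)(C)C)Cc1cc(CC=C(C)C)c(OC)c(OCc2ccc(OC)cc2)c1 | intermediate
18 | 2-[1-(TBS-oxy)-2-ArB-ethyl]-3-methoxy-5-[(4-methoxybenzyl)oxy]cyclohexa-2,4-dien-1-one (formed in the flask) | COC1=C(C(O[Si](C)(C)C(C)(C)C)Cc2cc(CC=C(C)C)c(OC)c(OCc3ccc(OC)cc3)c2)C(=O)CC(OCc2ccc(OC)cc2)=C1 | intermediate
19 | racemic 2-[1-(TBS-oxy)-2-ArB-ethyl]-3-methoxy-5-[(4-methoxybenzyl)oxy]phenol | COc1cc(OCc2ccc(OC)cc2)cc(O)c1C(O[Si](C)(C)C(C)(C)C)Cc1cc(CC=C(C)C)c(OC)c(OCc2ccc(OC)cc2)c1 | intermediate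
20 | racemic 2-(1-hydroxy-2-ArB-ethyl)-3-methoxy-5-[(4-methoxybenzyl)oxy]phenol | COc1cc(OCc2ccc(OC)cc2)cc(O)c1C(O)Cc1cc(CC=C(C)C)c(OC)c(OCc2ccc(OC)cc2)c1 | intermediate
21 | 2-ArB-1-{2-hydroxy-6-methoxy-4-[(4-methoxybenzyl)oxy]phenyl}ethan-1-one | COc1cc(OCc2ccc(OC)cc2)cc(O)c1C(=O)Cc1cc(CC=C(C)C)c(OC)c(OCc2ccc(OC)cc2)c1 | intermediate
22 | 2-ArB-3-(dimethylamino)-1-{2-hydroxy-6-methoxy-4-[(4-methoxybenzyl)oxy]phenyl}prop-2-en-1-one (enaminone, formed in the flask) | COc1cc(OCc2ccc(OC)cc2)cc(O)c1C(=O)C(=CN(C)C)c1cc(CC=C(C)C)c(OC)c(OCc2ccc(OC)cc2)c1 | intermediate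
23 | 5-methoxy-7-[(4-methoxybenzyl)oxy]-3-{4-methoxy-3-[(4-methoxybenzyl)oxy]-5-(3-methylbut-2-en-1-yl)phenyl}-4H-chromen-4-one | COc1ccc(COc2cc(OC)c3c(c2)occ(-c2cc(CC=C(C)C)c(OC)c(OCc4ccc(OC)cc4)c2)c3=O)cc1 | intermediate
24 | 7-hydroxy-3-[3-hydroxy-4-methoxy-5-(3-methylbut-2-en-1-yl)phenyl]-5-methoxy-4H-chromen-4-one | COc1c(O)cc(-c2coc3cc(O)cc(OC)c3c2=O)cc1CC=C(C)C | target

**Step count and risks**

Total: 15 steps. Longest linear sequence: 13 steps (steps 1–8 and 11–15); the cyclobutenone branch (steps 9–10) joins at step 11.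

The three steps most likely to fail:

1. Step 11 (benzannulation). The alkoxyvinylketene may dimerise or polymerise faster than the hindered ynol ether captures it. The product phenol may be acylated by excess ketene, and the alkynyl ether may decompose on prolonged heating. Slow addition of 14 and a brief K2CO3/MeOH treatment of the crude product (to return any O-acylated phenol) are the first remedies. The fallback abandons the benzannulation and brings ring A in preformed. It sets out from aldehyde 7 and returns at target 24. Commercial 4-bromo-3,5-dimethoxyphenol is alkylated (PMBCl, K2CO3, DMF) to 2-bromo-1,3-dimethoxy-5-[(4-methoxybenzyl)oxy]benzene F1. Bromine–lithium exchange (n-BuLi, THF, −78 °C) gives {2,6-dimethoxy-4-[(4-methoxybenzyl)oxy]phenyl}lithium F2, which is added to 7 to give racemic 2-ArB-1-{2,6-dimethoxy-4-[(4-methoxybenzyl)oxy]phenyl}ethan-1-ol F3. DMP oxidation gives the ketone 2-ArB-1-{2,6-dimethoxy-4-[(4-methoxybenzyl)oxy]phenyl}ethan-1-one F4. BCl3 (CH2Cl2, −78 → 0 °C) then cleaves one of the two equivalent methyl ethers ortho to the carbonyl by chelation, together with both PMB ethers, to give 1-(2,4-dihydroxy-6-methoxyphenyl)-2-[3-hydroxy-4-methoxy-5-(3-methylbut-2-en-1-yl)phenyl]ethan-1-one F5. DMF-DMA in THF at 60 °C converts F5 through the enaminone 3-(dimethylamino)-1-(2,4-dihydroxy-6-methoxyphenyl)-2-[3-hydroxy-4-methoxy-5-(3-methylbut-2-en-1-yl)phenyl]prop-2-en-1-one F6 (not isolated) directly into 24.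

2. Step 13 (oxidation beside a free phenol). The pentavalent iodine reagent may dearomatise the electron-rich phenol. The doubly activated benzylic alcohol may also ionise under the acetic acid released and dehydrate to the stilbene. The fallback masks the phenol before the alcohol is freed. It sets out from 19 and returns at 21. Allylation of 19 (allyl bromide, K2CO3, DMF) gives racemic tert-butyl(1-{2-(allyloxy)-6-methoxy-4-[(4-methoxybenzyl)oxy]phenyl}-2-ArB-ethoxy)dimethylsilane F7. TBAF gives racemic 1-{2-(allyloxy)-6-methoxy-4-[(4-methoxybenzyl)oxy]phenyl}-2-ArB-ethan-1-ol F8. DMP oxidation, now without a free phenol, gives 1-{2-(allyloxy)-6-methoxy-4-[(4-methoxybenzyl)oxy]phenyl}-2-ArB-ethan-1-one F9. Deallylation with Pd(PPh3)4 (zerovalent palladium) and morpholine in THF gives 21.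

3. Step 15 (global deprotection). The 4-methoxybenzyl cation may re-alkylate the liberated electron-rich phenols, and the acid may hydrate or shift the prenyl double bond. The fallback replaces acidolysis by oxidative cleavage. It sets out from 23 and returns at 24: DDQ in CH2Cl2 with pH 7 buffer at 0 °C → rt removes both aryl PMB ethers as 4-methoxybenzaldehyde. This fallback makes no new compound (F0).

Further compounds
F1 | step 11 | 2-bromo-1,3-dimethoxy-5-[(4-methoxybenzyl)oxy]benzene | COc1ccc(COc2cc(OC)c(Br)c(OC)c2)cc1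
F2 | step 11 | {2,6-dimethoxy-4-[(4-methoxybenzyl)oxy]phenyl}lithium | [Li]c1c(OC)cc(OCc2ccc(OC)cc2)cc1OC
F3 | step 11 | racemic 2-ArB-1-{2,6-dimethoxy-4-[(4-methoxybenzyl)oxy]phenyl}ethan-1-ol | COc1ccc(COc2cc(OC)c(C(O)Cc3cc(CC=C(C)C)c(OC)c(OCc4ccc(OC)cc4)c3)c(OC)c2)cc1
F4 | step 11 | 2-ArB-1-{2,6-dimethoxy-4-[(4-methoxybenzyl)oxy]phenyl}ethan-1-one | COc1ccc(COc2cc(OC)c(C(=O)Cc3cc(CC=C(C)C)c(OC)c(OCc4ccc(OC)cc4)c3)c(OC)c2)cc1
F5 | step 11 | 1-(2,4-dihydroxy-6-methoxyphenyl)-2-[3-hydroxy-4-methoxy-5-(3-methylbut-2-en-1-yl)phenyl]ethan-1-one | COc1cc(O)cc(O)c1C(=O)Cc1cc(CC=C(C)C)c(OC)c(O)c1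
F6 | step 11 | 3-(dimethylamino)-1-(2,4-dihydroxy-6-methoxyphenyl)-2-[3-hydroxy-4-methoxy-5-(3-methylbut-2-en-1-yl)phenyl]prop-2-en-1-one | COc1cc(O)cc(O)c1C(=O)C(=CN(C)C)c1cc(CC=C(C)C)c(OC)c(O)c1
F7 | step 13 | racemic tert-butyl(1-{2-(allyloxy)-6-methoxy-4-[(4-methoxybenzyl)oxy]phenyl}-2-ArB-ethoxy)dimethylsilane | C=CCOc1cc(OCc2ccc(OC)cc2)cc(OC)c1C(O[Si](C)(C)C(C)(C)C)Cc1cc(CC=C(C)C)c(OC)c(OCc2ccc(OC)cc2)c1
F8 | step 13 | racemic 1-{2-(allyloxy)-6-methoxy-4-[(4-methoxybenzyl)oxy]phenyl}-2-ArB-ethan-1-ol | C=CCOc1cc(OCc2ccc(OC)cc2)cc(OC)c1C(O)Cc1cc(CC=C(C)C)c(OC)c(OCc2ccc(OC)cc2)c1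
F9 | step 13 | 1-{2-(allyloxy)-6-methoxy-4-[(4-methoxybenzyl)oxy]phenyl}-2-ArB-ethan-1-one | C=CCOc1cc(OCc2ccc(OC)cc2)cc(OC)c1C(=O)Cc1cc(CC=C(C)C)c(OC)c(OCc2ccc(OC)cc2)c1
F0 | step 15 | none | none
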